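**Strategy.** The chroman (benzo ring A, pyran ring C) is cut at O1–C2, C2–C3 and C4–C4a, leaving three components: homoallylic alcohol 4, aldehyde 7 and the symmetric acylphloroglucinol 6. In one flask a Prins cyclization and Friedel–Crafts capture first fold them into an all-cis tetrahydropyran; its 4-alkoxybenzylic ring C–O bond then ionises and the neighbouring phenol closes ring C. The step exploits two features: C2 is a benzylic ether carbon bearing a 4-oxyphenyl group, and C4 stands 1,3 to the side-chain carbinol carbon, so C2–C3–C4–CH2–CH(O) can be held in a temporary tetrahydropyran whose oxygen becomes the side-chain hydroxyl and relays its configuration to C4.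

Key step: step 5

Remark: in step 5 only the released side-chain hydroxyl is taken to be silylated (9); the hindered, acidic phenols of 8 and 9 are written free, since the triflic acid present protodesilylates aryl silyl ethers.

**Step 1**
Reactants: 1 3-(4-hydroxyphenyl)propan-1-ol
Product: 2 3-[4-(allyloxy)phenyl]propan-1-ol
Conditions: allyl bromide, K2CO3, acetone, reflux
Reagents that add atoms: allyl bromide, C=CCBr
Why: Williamson etherification in which K2CO3 deprotonates only the phenol, so the primary alcohol should stay free.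

**Step 2**
Reactants: 2 3-[4-(allyloxy)phenyl]propan-1-ol
Product: 3 3-[4-(allyloxy)phenyl]propanal
Conditions: TEMPO (10 mol%), PhI(OAc)2, CH2Cl2, rt
Reagents that add atoms: none
Why: Oxoammonium (TEMPO) oxidation of a primary alcohol stops at the aldehyde and should leave the aryl allyl ether untouched.

**Step 3**
Reactants: 3 3-[4-(allyloxy)phenyl]propanal
Product: 4 (3R)-1-[4-(allyloxy)phenyl]hex-5-en-3-ol
Conditions: (−)-Ipc2B(allyl) (1 M in pentane), Et2O, −78 °C; then NaOH, H2O2
Reagents that add atoms: (−)-B-allyldiisopinocampheylborane, C=CCB([C@@H]1C[C@@H]2C[C@H]([C@H]1C)C2(C)C)[C@@H]1C[C@@H]2C[C@H]([C@H]1C)C2(C)C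
Why: Brown allylboration through a chair Zimmerman–Traxler transition state, in which the (−)-reagent (from (+)-α-pinene) delivers allyl to the Si face of the aliphatic aldehyde and so should set the (R)-carbinol.

**Step 4**
Reactants: 5 1-(2,4,6-trihydroxyphenyl)ethan-1-one
Product: 6 4-acetyl-3,5-dihydroxyphenyl pivalate
Conditions: pivaloyl chloride (1.0 equiv), Et3N, THF, −20 to 0 °C
Reagents that add atoms: pivaloyl chloride, CC(C)(C)C(=O)Cl
Why: Kinetic O-acylation should occur at the para hydroxyl, which is the most acidic and the only one not flanking the acetyl group, so the product keeps two equivalent free ring positions.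

**Step 5**
Reactants: 4 (3R)-1-[4-(allyloxy)phenyl]hex-5-en-3-ol; 7 4-(allyloxy)benzaldehyde; 6 4-acetyl-3,5-dihydroxyphenyl pivalate
Product: 10 (2R,4S)-8-acetyl-2-[4-(allyloxy)phenyl]-4-{(2R)-4-[4-(allyloxy)phenyl]-2-hydroxybutyl}-7-hydroxychroman-5-yl pivalate, via all-cis tetrahydropyran 8 (not isolated), via trimethylsilyl ether 9 (not isolated)
Conditions: TMSOTf (3 equiv), CH2Cl2, −78 to 0 °C; aq NaHCO3; then citric acid, MeOH, rt
Reagents that add atoms: none
Why: TMSOTf condenses 4 with 7 to the (E)-oxocarbenium ion, whose terminal alkene attacks through a chair transition state (Prins cyclization, 6-endo-trig closure of the temporary tetrahydropyran) and whose tetrahydropyran-4-yl cation is captured equatorially by arene 6 (Friedel–Crafts) to give all-cis 8. On warming, the triflic acid formed ionises the 4-alkoxybenzylic ring C–O bond of 8 and the flanking phenol adds to the quinone-methide-like cation (6-exo-trig closure of ring C), the former ring oxygen leaving as the side-chain silyl ether 9. The closest known reaction types are the tandem Prins cyclization/Friedel–Crafts arylation of homoallylic alcohols with aryl aldehydes and the acid-promoted isomerisation of 2-aryltetrahydropyrans into benzopyrans by a neighbouring phenol. C4 is fixed by the (R)-carbinol of 4, which sits equatorial in the chair and places the arene cis to it (4S), while C2 is set last under thermodynamic control by reversible ionisation, the 2,4-trans (2R) epimer being expected because the C4 side chain turns pseudoaxial away from the peri C5 pivalate with the C2 aryl equatorial. The step needs one Friedel–Crafts site and one closing oxygen, secured because the two free positions of 6 are equivalent by symmetry, the para oxygen is blocked as the pivalate and the second ortho hydroxyl keeps the acetyl group hydrogen-bonded so that closure costs no chelate. The acyl and pivaloyloxy groups also temper the arene so that it should trap the tetrahydropyranyl cation but not the stabilised oxocarbenium ion, and silyl capture of the released alkoxide and the freed side-chain rotors should bias the transposition towards the chroman.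

**Step 6**
Reactants: 10 (2R,4S)-8-acetyl-2-[4-(allyloxy)phenyl]-4-{(2R)-4-[4-(allyloxy)phenyl]-2-hydroxybutyl}-7-hydroxychroman-5-yl pivalate
Product: 11 (2R,4S)-8-acetyl-2-[4-(allyloxy)phenyl]-4-{(2R)-4-[4-(allyloxy)phenyl]-2-hydroxybutyl}-7-methoxychroman-5-yl pivalate
Conditions: MeI, K2CO3, DMF, rt to 40 °C
Reagents that add atoms: iodomethane, CI
Why: Williamson O-methylation of the only phenol (the chelated C7 hydroxyl), under which the secondary alcohol is not deprotonated and the hindered pivalate should survive.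

**Step 7**
Reactants: 11 (2R,4S)-8-acetyl-2-[4-(allyloxy)phenyl]-4-{(2R)-4-[4-(allyloxy)phenyl]-2-hydroxybutyl}-7-methoxychroman-5-yl pivalate; 7 4-(allyloxy)benzaldehyde
Product: 12 (E)-1-[(2R,4S)-2-[4-(allyloxy)phenyl]-4-{(2R)-4-[4-(allyloxy)phenyl]-2-hydroxybutyl}-5-hydroxy-7-methoxychroman-8-yl]-3-[4-(allyloxy)phenyl]prop-2-en-1-one
Conditions: KOH, EtOH/H2O, rt; then aq NH4Cl
Reagents that add atoms: none
Why: Claisen–Schmidt condensation (aldol addition, E1cB dehydration to the (E)-enone) in which hydroxide also saponifies the aryl pivalate to release the C5 phenol, while the etherified C2 aryl group closes off any quinone methide pathway in base.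

**Step 8**
Reactants: 12 (E)-1-[(2R,4S)-2-[4-(allyloxy)phenyl]-4-{(2R)-4-[4-(allyloxy)phenyl]-2-hydroxybutyl}-5-hydroxy-7-methoxychroman-8-yl]-3-[4-(allyloxy)phenyl]prop-2-en-1-one
Product: 13 (E)-1-[(2R,4S)-5-hydroxy-4-[(2R)-2-hydroxy-4-(4-hydroxyphenyl)butyl]-2-(4-hydroxyphenyl)-7-methoxychroman-8-yl]-3-(4-hydroxyphenyl)prop-2-en-1-one
Conditions: Pd(PPh3)4 (10 mol%), N-methylaniline, THF, rt
Reagents that add atoms: none
Why: Tsuji–Trost deallylation in which zerovalent palladium ionises the three aryl allyl ethers and N-methylaniline traps the allyl groups under neutral conditions, so neither the enone nor the acid- and base-sensitive C2 benzylic ether should be touched.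

**Compound list**
1 | 3-(4-hydroxyphenyl)propan-1-ol | OCCCc1ccc(O)cc1 | starting material
2 | 3-[4-(allyloxy)phenyl]propan-1-ol | OCCCc1ccc(OCC=C)cc1 | intermediate
3 | 3-[4-(allyloxy)phenyl]propanal | O=CCCc1ccc(OCC=C)cc1 | intermediate
4 | (3R)-1-[4-(allyloxy)phenyl]hex-5-en-3-ol | C=CC[C@H](O)CCc1ccc(OCC=C)cc1 | intermediate
5 | 1-(2,4,6-trihydroxyphenyl)ethan-1-one | CC(=O)c1c(O)cc(O)cc1O | starting material
6 | 4-acetyl-3,5-dihydroxyphenyl pivalate | CC(=O)c1c(O)cc(OC(=O)C(C)(C)C)cc1O | intermediate
7 | 4-(allyloxy)benzaldehyde | O=Cc1ccc(OCC=C)cc1 | starting material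
8 | 4-acetyl-2-[(2R,4S,6R)-2-[4-(allyloxy)phenyl]-6-{2-[4-(allyloxy)phenyl]ethyl}oxan-4-yl]-3,5-dihydroxyphenyl pivalate (all-cis tetrahydropyran) | O1[C@@H](c2ccc(OCC=C)cc2)C[C@@H](c2c(O)c(C(C)=O)c(O)cc2OC(=O)C(C)(C)C)C[C@H]1CCc1ccc(OCC=C)cc1 | intermediate
9 | O-trimethylsilyl ether of 10 at the side-chain hydroxyl | Oc1cc(OC(=O)C(C)(C)C)c2c(c1C(C)=O)O[C@@H](c1ccc(OCC=C)cc1)C[C@@H]2C[C@H](O[Si](C)(C)C)CCc1ccc(OCC=C)cc1 | intermediate
10 | (2R,4S)-8-acetyl-2-[4-(allyloxy)phenyl]-4-{(2R)-4-[4-(allyloxy)phenyl]-2-hydroxybutyl}-7-hydroxychroman-5-yl pivalate | Oc1cc(OC(=O)C(C)(C)C)c2c(c1C(C)=O)O[C@@H](c1ccc(OCC=C)cc1)C[C@@H]2C[C@H](O)CCc1ccc(OCC=C)cc1 | intermediate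
11 | (2R,4S)-8-acetyl-2-[4-(allyloxy)phenyl]-4-{(2R)-4-[4-(allyloxy)phenyl]-2-hydroxybutyl}-7-methoxychroman-5-yl pivalate | COc1cc(OC(=O)C(C)(C)C)c2c(c1C(C)=O)O[C@@H](c1ccc(OCC=C)cc1)C[C@@H]2C[C@H](O)CCc1ccc(OCC=C)cc1 | intermediate
12 | (E)-1-[(2R,4S)-2-[4-(allyloxy)phenyl]-4-{(2R)-4-[4-(allyloxy)phenyl]-2-hydroxybutyl}-5-hydroxy-7-methoxychroman-8-yl]-3-[4-(allyloxy)phenyl]prop-2-en-1-one | COc1cc(O)c2c(c1C(=O)/C=C/c1ccc(OCC=C)cc1)O[C@@H](c1ccc(OCC=C)cc1)C[C@@H]2C[C@H](O)CCc1ccc(OCC=C)cc1 | intermediate
13 | (E)-1-[(2R,4S)-5-hydroxy-4-[(2R)-2-hydroxy-4-(4-hydroxyphenyl)butyl]-2-(4-hydroxyphenyl)-7-methoxychroman-8-yl]-3-(4-hydroxyphenyl)prop-2-en-1-one | COc1cc(O)c2c(c1C(=O)/C=C/c1ccc(O)cc1)O[C@@H](c1ccc(O)cc1)C[C@@H]2C[C@H](O)CCc1ccc(O)cc1 | target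

**Step count and risks**
Total step count: 8. Longest linear sequence: 7 steps (1, 2, 3, 5, 6, 7, 8).

Steps most likely to fail:

1. Step 5. The transposition may stop at a tetrahydropyran/chroman equilibrium because the released side-chain oxygen re-closes in competition with the phenol. The arene may also intercept the oxocarbenium ion before it cyclises, and 2-oxonia-Cope exchange may erode enantiopurity. The fallback sets out from 8, isolated by quenching step 5 at −40 °C before the transposition begins, and comes back at 10. Dimethylboron bromide (Me2BBr, CH2Cl2, −78 °C) should cleave the benzylic ring C–O bond of 8 by bromide capture, holding the side-chain oxygen as a borinate. Hydrolytic work-up would give 4-acetyl-2-[(3S,5R)-1-bromo-5-hydroxy-1,7-bis(4-(allyloxy)phenyl)heptan-3-yl]-3,5-dihydroxyphenyl pivalate F1. In aqueous NaHCO3 the acidic ring A phenol, present as phenoxide, should displace the benzylic bromide (Williamson closure, 6-exo-tet) faster than the neutral alcohol. This gives 10 under conditions that cannot re-equilibrate; a product-like transition state is expected to favour the same 2,4-trans arrangement.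

2. Step 7. Once the pivalate is saponified, the hindered ketone carries a para phenoxide and may enolise too slowly, so condensation stalls while the aldehyde is lost to Cannizzaro disproportionation. The fallback sets out from 11 and comes back at 13. K2CO3 in MeOH removes the pivalate to give 1-[(2R,4S)-2-[4-(allyloxy)phenyl]-4-{(2R)-4-[4-(allyloxy)phenyl]-2-hydroxybutyl}-5-hydroxy-7-methoxychroman-8-yl]ethan-1-one F2. Allyl bromide and K2CO3 in acetone convert it into the 5-allyloxy ketone F3. Condensation with 7 (KOH, EtOH) then runs on a non-ionised ketone and gives the tetra-O-allyl chalcone F4. The conditions of step 8 remove all four allyl ethers to give 13.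

3. Step 8. Removal of three allyl ethers may be incomplete, or the amine scavenger may add to the enone. The fallback sets out from 12 and comes back at 13. Isomerisation with [Ir(cod)(PMePh2)2]PF6 (activated with H2, THF, rt) should give the tris[(E)-prop-1-enyl] ether F5. Its enol ethers are then hydrolysed under neutral conditions with HgCl2 and HgO in acetone/water to give 13.

**Further compounds**
F1 | step 5 | 4-acetyl-2-[(3S,5R)-1-bromo-5-hydroxy-1,7-bis(4-(allyloxy)phenyl)heptan-3-yl]-3,5-dihydroxyphenyl pivalate (C1 epimers) | CC(=O)c1c(O)cc(OC(=O)C(C)(C)C)c(c1O)[C@H](CC(Br)c1ccc(OCC=C)cc1)C[C@H](O)CCc1ccc(OCC=C)cc1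
F2 | step 7 | 1-[(2R,4S)-2-[4-(allyloxy)phenyl]-4-{(2R)-4-[4-(allyloxy)phenyl]-2-hydroxybutyl}-5-hydroxy-7-methoxychroman-8-yl]ethan-1-one | COc1cc(O)c2c(c1C(C)=O)O[C@@H](c1ccc(OCC=C)cc1)C[C@@H]2C[C@H](O)CCc1ccc(OCC=C)cc1
F3 | step 7 | 1-[(2R,4S)-5-(allyloxy)-2-[4-(allyloxy)phenyl]-4-{(2R)-4-[4-(allyloxy)phenyl]-2-hydroxybutyl}-7-methoxychroman-8-yl]ethan-1-one | COc1cc(OCC=C)c2c(c1C(C)=O)O[C@@H](c1ccc(OCC=C)cc1)C[C@@H]2C[C@H](O)CCc1ccc(OCC=C)cc1
F4 | step 7 | (E)-1-[(2R,4S)-5-(allyloxy)-2-[4-(allyloxy)phenyl]-4-{(2R)-4-[4-(allyloxy)phenyl]-2-hydroxybutyl}-7-methoxychroman-8-yl]-3-[4-(allyloxy)phenyl]prop-2-en-1-one | COc1cc(OCC=C)c2c(c1C(=O)/C=C/c1ccc(OCC=C)cc1)O[C@@H](c1ccc(OCC=C)cc1)C[C@@H]2C[C@H](O)CCc1ccc(OCC=C)cc1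
F5 | step 8 | tris[(E)-prop-1-enyl] ether of 13 at the three 4-hydroxyphenyl oxygens | COc1cc(O)c2c(c1C(=O)/C=C/c1ccc(O/C=C/C)cc1)O[C@@H](c1ccc(O/C=C/C)cc1)C[C@@H]2C[C@H](O)CCc1ccc(O/C=C/C)cc1
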